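## Retrosynthetic overview
- Target (27) ⇐ global demethylation of the nonamethyl ether 26 ⇐ Heck coupling of 4-methoxystyrene onto the aryl bromide 25. The styryl group goes on last so that no alkene is near the carbene radicals.
- Each of the three trans-2,3-diaryl-dihydrobenzofurans (C7/C8 pairs) forms in one Co(II)-metalloradical step. A diaryl diazo compound carrying an ortho ArO–CH2Ar(OMe) group undergoes 1,5-HAT then radical C–C closure. The catalyst enantiomer is A/B/A, which matches the alternating R,R / S,S / R,R pattern of the target.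
- Rings close from the D end to the A end: BF3, then BF2, then BF1. Each diaryl ketone comes from an aryllithium (from the previous aryl bromide) plus the bromo-aldehyde 10, followed by oxidation. The Br left on each new ring is the handle for the next cycle.
- All carbon skeletons derive from resorcinol, p-cresol and 4-iodophenol.

Assumptions: (1) Methyl ethers are the protecting groups, removed at the end by BBr3. (2) Co(II) amidoporphyrin enantiomer **Cat-A** delivers (2R,3R) benzofurans and **Cat-B** delivers (2S,3S). The assignment of A and B is confirmed by a small screen, and catalyst control is assumed to override the remote stereocentres.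

## Route

**Step 1**
Reactants: 1 resorcinol
Product: 2 1,3-dimethoxybenzene
Conditions: MeI, K2CO3, acetone, reflux
Reagents that add atoms: MeI, CI
Why: Williamson bis-O-methylation.

**Step 2**
Reactants: 2
Product: 3 2-(3,5-dimethoxyphenyl)-4,4,5,5-tetramethyl-1,3,2-dioxaborolane
Conditions: B2pin2, [Ir(OMe)(cod)]2 / dtbpy, THF, 80 °C
Reagents that add atoms: B2pin2, CC1(C)OB(OC1(C)C)B1OC(C)(C)C(C)(C)O1
Why: Ir-catalysed C–H borylation is governed by sterics, so it occurs at C5, meta to both OMe groups. This installs the "5-position" handle that electrophilic substitution cannot reach.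

**Step 3**
Reactants: 3
Product: 4 1-bromo-3,5-dimethoxybenzene
Conditions: CuBr2, MeOH/H2O, 80 °C
Reagents that add atoms: CuBr2, Br[Cu]Br
Why: Cu(II)-mediated bromodeboronation of the aryl Bpin.

**Step 4**
Reactants: 4
Product: 5 2-bromo-4,6-dimethoxybenzaldehyde
Conditions: POCl3, DMF, 0 °C → 80 °C
Reagents that add atoms: DMF, CN(C)C=O (supplies CHO)
Why: Vilsmeier formylation goes at C2, ortho to Br and OMe and para to the other OMe.

**Step 5**
Reactants: 5
Product: 6 2-bromo-6-hydroxy-4-methoxybenzaldehyde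
Conditions: BCl3, CH2Cl2, –78 → 0 °C
Reagents that add atoms: none
Why: BCl3 chelates the aldehyde and selectively cleaves the OMe ortho to the CHO; the para OMe stays.

**Step 6**
Reactants: 7 p-cresol
Product: 8 4-methylanisole
Conditions: MeI, K2CO3, acetone, reflux
Reagents that add atoms: MeI, CI
Why: O-methylation.

**Step 7**
Reactants: 8
Product: 9 4-methoxybenzyl bromide
Conditions: NBS, AIBN, PhCF3, 80 °C
Reagents that add atoms: NBS, BrN1C(=O)CCC1=O
Why: Wohl–Ziegler benzylic radical bromination; the para-OMe weakens the benzylic C–H and directs the reaction to the methyl group.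

**Step 8**
Reactants: 6 + 9
Product: 10 2-bromo-4-methoxy-6-[(4-methoxybenzyl)oxy]benzaldehyde
Conditions: K2CO3, DMF, rt
Reagents that add atoms: none beyond reactant 9
Why: Williamson etherification gives the ArO–CH2Ar' unit that serves as the 1,5-HAT donor, and leaves the CHO and ArBr handles intact. Compound 10 is used three times, as a separate batch for each ring.

**Step 9**
Reactants: 11 4-iodophenol
Product: 12 4-iodoanisole
Conditions: MeI, K2CO3, acetone, reflux
Reagents that add atoms: MeI, CI
Why: O-methylation.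

**Step 10**
Reactants: 12
Product: 13 4-methoxystyrene
Conditions: potassium vinyltrifluoroborate, PdCl2(dppf), Cs2CO3, THF/H2O, 85 °C
Reagents that add atoms: C=C[B-](F)(F)F.[K+] (supplies vinyl)
Why: Suzuki–Miyaura vinylation.

**Step 11**
Reactants: 4 + 10
Product: 14 (3,5-dimethoxyphenyl)[2-bromo-4-methoxy-6-(4-methoxybenzyloxy)phenyl]methanol (racemic)
Conditions: n-BuLi, THF, –78 °C (ArBr → ArLi), then 10
Reagents that add atoms: none
Why: Br/Li exchange followed by 1,2-addition to the aldehyde. The carbinol stereocentre is destroyed in the next step.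

**Step 12**
Reactants: 14
Product: 15 the diaryl ketone (ring D / ring C)
Conditions: Dess–Martin periodinane, NaHCO3, CH2Cl2, rt
Reagents that add atoms: none
Why: Mild oxidation; the PMB-type ether and ArBr survive.

**Step 13**
Reactants: 15
Product: 16 the N-tosylhydrazone of 15
Conditions: TsNHNH2, PPTS (cat.), 4 Å MS, toluene, 80 °C
Reagents that add atoms: TsNHNH2, Cc1ccc(cc1)S(=O)(=O)NN
Why: Hydrazone condensation under mild acid, which avoids ionising the benzylic ethers. The tosylhydrazone is a bench-stable diazo precursor.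

**Step 14 (key radical step, ring BF3)**
Reactants: 16
Product: 17 (2R,3R)-4-bromo-3-(3,5-dimethoxyphenyl)-6-methoxy-2-(4-methoxyphenyl)-2,3-dihydrobenzofuran
Conditions: Cat-A (Co(II) chiral amidoporphyrin, 5 mol %), Cs2CO3, 4 Å MS, toluene, 60 °C
Reagents that add atoms: none (base and catalyst only; TsH and N2 are lost)
Why: Base converts 16 to the diaryldiazomethane. Co(II) gives a Co(III)-carbene radical, which abstracts the activated ArO–CH2–Ar' hydrogen (1,5-HAT). The resulting benzylic radical closes onto the Co-bound carbon (5-exo radical substitution), forming C2–C3 with trans selectivity. The chiral pocket sets the absolute configuration, giving (2R,3R).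
Proposed new method: this extends Co(II)-metalloradical 1,5-C–H alkylation of α-aryl diazomethanes (known to give chiral 2,3-dihydrobenzofurans) to a hindered diaryl carbene that carries its second aryl group directly. The ring C a1–Br survives Co(II).

**Step 15**
Reactants: 17 + 10
Product: 18 carbinol [(2R,3R)-benzofuran-4-yl][2-bromo-4-methoxy-6-(4-methoxybenzyloxy)phenyl]methanol (epimeric at carbinol)
Conditions: t-BuLi (2.1 equiv), THF, –78 °C, then 10
Reagents that add atoms: none
Why: Br/Li exchange at ring C, then 1,2-addition. The benzylic C–H and C–O stereocentres of 17 are not touched at –78 °C.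

**Step 16**
Reactants: 18
Product: 19 the diaryl ketone (ring C / ring B)
Conditions: DMP, NaHCO3, CH2Cl2, rt
Reagents that add atoms: none
Why: Oxidation destroys the carbinol stereocentre.

**Step 17**
Reactants: 19
Product: 20 the N-tosylhydrazone of 19
Conditions: TsNHNH2, PPTS, 4 Å MS, toluene, 80 °C
Reagents that add atoms: TsNHNH2, Cc1ccc(cc1)S(=O)(=O)NN
Why: Hydrazone condensation, as in Step 13.

**Step 18 (key radical step, ring BF2)**
Reactants: 20
Product: 21 (2S,3S)-4-bromo-6-methoxy-2-(4-methoxyphenyl)-3-[(2R,3R)-3-(3,5-dimethoxyphenyl)-6-methoxy-2-(4-methoxyphenyl)-2,3-dihydrobenzofuran-4-yl]-2,3-dihydrobenzofuran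
Conditions: Cat-B (enantiomer of Cat-A, 5 mol %), Cs2CO3, 4 Å MS, toluene, 60 °C
Reagents that add atoms: none
Why: Same 1,5-HAT / radical-substitution cascade. The only available donor is the ring B aryl–O–CH2Ar' group. The enantiomeric catalyst installs the (2S,3S) centres, which invert the sense relative to BF3.
Proposed new method: as in Step 14. The extra requirement is that catalyst control overrides the two remote (R,R) centres; the likely outcome is a matched/mismatched catalyst effect.

**Step 19**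
Reactants: 21 + 10
Product: 22 carbinol (ring B-4-yl)(ring A aryl)methanol
Conditions: t-BuLi (2.1 equiv), THF, –78 °C, then 10
Reagents that add atoms: none
Why: Br/Li exchange at ring B, then 1,2-addition.

**Step 20**
Reactants: 22
Product: 23 the diaryl ketone (ring B / ring A)
Conditions: DMP, NaHCO3, CH2Cl2, rt
Reagents that add atoms: none
Why: Oxidation.

**Step 21**
Reactants: 23
Product: 24 the N-tosylhydrazone of 23
Conditions: TsNHNH2, PPTS, 4 Å MS, toluene, 80 °C
Reagents that add atoms: TsNHNH2, Cc1ccc(cc1)S(=O)(=O)NN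
Why: Hydrazone condensation.

**Step 22 (key radical step, ring BF1)**
Reactants: 24
Product: 25 (2R,3R)-4-bromo-6-methoxy-2-(4-methoxyphenyl)-3-{(2S,3S)-6-methoxy-2-(4-methoxyphenyl)-3-[(2R,3R)-3-(3,5-dimethoxyphenyl)-6-methoxy-2-(4-methoxyphenyl)-2,3-dihydrobenzofuran-4-yl]-2,3-dihydrobenzofuran-4-yl}-2,3-dihydrobenzofuran
Conditions: Cat-A, Cs2CO3, 4 Å MS, toluene, 60 °C
Reagents that add atoms: none
Why: Same cascade with the ring A aryl–O–CH2Ar' group as donor; Cat-A gives (2R,3R). No alkene is present, so carbene-radical addition to a styrene (indene formation) cannot compete.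
Proposed new method: as in Step 14.

**Step 23**
Reactants: 25 + 13
Product: 26 the nonamethyl ether of the target with E-stilbene
Conditions: Pd(OAc)2, P(t-Bu)3·HBF4, Cy2NMe, dioxane, 100 °C
Reagents that add atoms: none beyond reactant 13
Why: Mizoroki–Heck coupling of the ring A aryl bromide with 4-methoxystyrene gives the E-stilbene selectively. The benzylic stereocentres are inert to these conditions.

**Step 24**
Reactants: 26
Product: 27 Miyabenol A (target)
Conditions: BBr3 (≈20 equiv), CH2Cl2, –78 °C → 0 °C; then MeOH/aq. NaHCO3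
Reagents that add atoms: none
Why: BBr3 cleaves aryl methyl ethers and leaves the E-alkene and the dihydrobenzofurans intact, as in resveratrol-oligomer end-game chemistry.

## Compound list
1 | resorcinol | Oc1cccc(O)c1 | starting material
2 | 1,3-dimethoxybenzene | COc1cccc(OC)c1 | intermediate
3 | 3,5-dimethoxyphenyl-Bpin | COc1cc(OC)cc(c1)B1OC(C)(C)C(C)(C)O1 | intermediate
4 | 1-bromo-3,5-dimethoxybenzene | COc1cc(Br)cc(OC)c1 | intermediate
5 | 2-bromo-4,6-dimethoxybenzaldehyde | COc1cc(Br)c(C=O)c(OC)c1 | intermediate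
6 | 2-bromo-6-hydroxy-4-methoxybenzaldehyde | COc1cc(Br)c(C=O)c(O)c1 | intermediate
7 | p-cresol | Cc1ccc(O)cc1 | starting material
8 | 4-methylanisole | Cc1ccc(OC)cc1 | intermediate
9 | 4-methoxybenzyl bromide | BrCc1ccc(OC)cc1 | intermediate
10 | 2-bromo-4-methoxy-6-(4-methoxybenzyloxy)benzaldehyde | COc1cc(Br)c(C=O)c(OCc2ccc(OC)cc2)c1 | intermediate
11 | 4-iodophenol | Oc1ccc(I)cc1 | starting material
12 | 4-iodoanisole | COc1ccc(I)cc1 | intermediate
13 | 4-methoxystyrene | C=Cc1ccc(OC)cc1 | intermediate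
14 | diaryl carbinol (ring D / ring C) | COc1cc(OC)cc(c1)C(O)c1c(Br)cc(OC)cc1OCc1ccc(OC)cc1 | intermediate
15 | diaryl ketone (ring D / ring C) | COc1cc(OC)cc(c1)C(=O)c1c(Br)cc(OC)cc1OCc1ccc(OC)cc1 | intermediate
16 | N-tosylhydrazone of 15 | COc1cc(OC)cc(c1)C(=NNS(=O)(=O)c1ccc(C)cc1)c1c(Br)cc(OC)cc1OCc1ccc(OC)cc1 | intermediate
17 | BF3 benzofuran bromide (2R,3R) | Brc2cc(OC)cc5c2[C@@H](c2cc(OC)cc(OC)c2)[C@H](c2ccc(OC)cc2)O5 | intermediate
18 | carbinol (ring C / ring B) | OC(c2c(Br)cc(OC)cc2OCc2ccc(OC)cc2)c2cc(OC)cc5c2[C@@H](c2cc(OC)cc(OC)c2)[C@H](c2ccc(OC)cc2)O5 | intermediate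
19 | ketone (ring C / ring B) | O=C(c2c(Br)cc(OC)cc2OCc2ccc(OC)cc2)c2cc(OC)cc5c2[C@@H](c2cc(OC)cc(OC)c2)[C@H](c2ccc(OC)cc2)O5 | intermediate
20 | N-tosylhydrazone of 19 | Cc1ccc(cc1)S(=O)(=O)NN=C(c2c(Br)cc(OC)cc2OCc2ccc(OC)cc2)c2cc(OC)cc5c2[C@@H](c2cc(OC)cc(OC)c2)[C@H](c2ccc(OC)cc2)O5 | intermediate
21 | bis-benzofuran bromide (BF2 S,S; BF3 R,R) | Brc2cc(OC)cc4c2[C@H](c2cc(OC)cc5c2[C@@H](c2cc(OC)cc(OC)c2)[C@H](c2ccc(OC)cc2)O5)[C@@H](c2ccc(OC)cc2)O4 | intermediate
22 | carbinol (ring B / ring A) | OC(c2c(Br)cc(OC)cc2OCc2ccc(OC)cc2)c2cc(OC)cc4c2[C@H](c2cc(OC)cc5c2[C@@H](c2cc(OC)cc(OC)c2)[C@H](c2ccc(OC)cc2)O5)[C@@H](c2ccc(OC)cc2)O4 | intermediate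
23 | ketone (ring B / ring A) | O=C(c2c(Br)cc(OC)cc2OCc2ccc(OC)cc2)c2cc(OC)cc4c2[C@H](c2cc(OC)cc5c2[C@@H](c2cc(OC)cc(OC)c2)[C@H](c2ccc(OC)cc2)O5)[C@@H](c2ccc(OC)cc2)O4 | intermediate
24 | N-tosylhydrazone of 23 | Cc1ccc(cc1)S(=O)(=O)NN=C(c2c(Br)cc(OC)cc2OCc2ccc(OC)cc2)c2cc(OC)cc4c2[C@H](c2cc(OC)cc5c2[C@@H](c2cc(OC)cc(OC)c2)[C@H](c2ccc(OC)cc2)O5)[C@@H](c2ccc(OC)cc2)O4 | intermediate
25 | tris-benzofuran aryl bromide | Brc2cc(OC)cc3c2[C@@H](c2cc(OC)cc4c2[C@H](c2cc(OC)cc5c2[C@@H](c2cc(OC)cc(OC)c2)[C@H](c2ccc(OC)cc2)O5)[C@@H](c2ccc(OC)cc2)O4)[C@H](c2ccc(OC)cc2)O3 | intermediate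
26 | nonamethyl ether of the target | COc1ccc(/C=C/c2cc(OC)cc3c2[C@@H](c2cc(OC)cc4c2[C@H](c2cc(OC)cc5c2[C@@H](c2cc(OC)cc(OC)c2)[C@H](c2ccc(OC)cc2)O5)[C@@H](c2ccc(OC)cc2)O4)[C@H](c2ccc(OC)cc2)O3)cc1 | intermediate
27 | Miyabenol A | Oc1ccc(/C=C/c2cc(O)cc3c2[C@@H](c2cc(O)cc4c2[C@H](c2cc(O)cc5c2[C@@H](c2cc(O)cc(O)c2)[C@H](c2ccc(O)cc2)O5)[C@@H](c2ccc(O)cc2)O4)[C@H](c2ccc(O)cc2)O3)cc1 | target

## Totals
Total steps: 24. Longest linear sequence: 20 (resorcinol → 2 → 3 → 4 → 5 → 6 → 10 → 14 → … → 25 → 26 → 27).

## Three steps most likely to fail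
1. **Steps 14/18/22, Co(II)-metalloradical cyclisation of hindered diaryl carbenes.** The carbene is 2,6-disubstituted, and catalyst control must override the remote stereocentres.
2. **Steps 13/17/21, tosylhydrazone formation on 2,6-disubstituted diaryl ketones.**
   - Fallback: convert the ketone to the thioketone (Lawesson's reagent), treat it with hydrazine, and oxidise with MnO2 to the isolated diaryldiazomethane. This goes to the same Co step.
3. **Step 24, BBr3 removal of nine methyl ethers.** It risks opening or epimerising the p-anisyl-stabilised benzylic C–O bonds of the dihydrobenzofurans.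
   - Fallback: rebuild the sequence with MOM ethers on all ring oxygens from Step 1 (MOM-resorcinol → Ir borylation, and so on). The deprotection then becomes a mild HCl/MeOH step with no Lewis acid.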